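Oak's curve cannot be flattening for want of reagent, since that charge allows 60.0 % of the substrate, the limiting reagent being the reagent, and the last reading stands lower, at 46.7 %.

| setting | oak | maple | flask |
|---|---|---|---|
| substrate | 0.050 M | 0.050 M | 0.050 M |
| reagent | 0.030 M | 0.030 M | 0.0300 M |
| capture agent | 2.5 mM | 3.8 mM | 2.50 mM |
| free catalyst | 0.10 mM | 0.10 mM | 0.10 mM |
| remark | the very flask that is asked about, followed so far | run made earlier |  |
| time |  |  | 8.0 d |
- oak (time / d: product / %): 0.417: 16.5; 0.625: 21.5; 1.04: 28.6; 1.67: 36.1; 3.00: 43.9; 5.00: 46.7
- maple (time / h: product / %): 1.50: 2.4; 2.50: 4.8; 4.00: 7.0; 8.00: 12.4; 12.0: 16.5; 20.0: 21.6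

(readings scatter by 0.3 percentage points)
- winter: at 8.0 d add free catalyst, 100 % of the amount charged, then wait 2.5 d
- dusk: at 8.0 d add reagent, 100 % of the amount charged, then wait 2.5 d
- noon: at 8.0 d take out 90 % of the product then present, then wait 2.5 d
- midnight: change nothing and wait 2.5 d more
- product taken out counts as made
- additions bring no volume worth counting
1. product, in percent of the substrate first charged, at 8.0 d
2. the option that brings most further product ("none" if no option brings more than 2 percentage points) (winter / dusk / noon / midnight / none)
3. product present, with what was taken out counted in, in percent of the substrate first charged, after dusk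
4. product present, with what was taken out counted in, in percent of the substrate first charged, after midnight

Something else is failing in oak, and capture agent looks involved: maple, charged with more of it, needs 12.0 h for the 16.5 % that oak reached in 10.01 h.

For your quick number, my own reckoning replaces each stretch of curve by its mean. If every turnover risks the catalyst equally, and the run-down of substrate and reagent is set aside, rate falls in a straight line with product. Oak's last two stretches give 0.0586 d⁻¹ at 40.0 % product, then 0.0140 d⁻¹ at 45.3 %. That line reaches zero rate at 47.0 %. The same line through maple's last two stretches gives 26.6 %.

Multiply each plateau by its capture charge. The result, 1.17 mM for oak and 1.01 mM for maple, is the catalyst's budget: with substrate and catalyst charges held, the capture charge at which the plateau would equal the whole substrate. The two differ by 16.1 %. Both are readings with their scatter, and maple's plateau lies further past its last reading than oak's, so that scatter is stretched further there, and the gap cannot be put down to the straight line.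

So oak ends near 47.0 % by this line. Winter brings fresh catalyst, but the reagent leaves room for about 13 percentage points. Dusk and noon add no catalyst.

The forecast says 47.5 % (range 46.8 % to 49 %), which stands above my line. It gives 48.2 % after dusk, 47.7 % after midnight, and winter as best, on the grounds “Progressive catalyst loss, faster with more capture agent, fits best”.

The flask gives 49.0 % at 8.0 d, 49.8 % after dusk and 49.5 % after midnight; winter is best, with 11 points, inside the room reckoned.

    substrate + free catalyst → catalyst intermediate A (k = 6.10 M⁻¹ s⁻¹)
    catalyst intermediate A → catalyst intermediate B (k = 0.0230 s⁻¹)
    reagent + catalyst intermediate B ⇌ catalyst intermediate C (K = 39.0 M⁻¹, k = 1.10 M⁻¹ s⁻¹)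
    catalyst intermediate C ⇌ catalyst intermediate D (K = 0.590, k = 0.0230 s⁻¹)
    catalyst intermediate D → free catalyst + product (k = 0.0220 s⁻¹)
    capture agent + catalyst intermediate D → trapped intermediate (k = 0.0360 M⁻¹ s⁻¹)

At 8.00 d the trapped intermediate holds 98.2 % of the catalyst, while 18 % of the reagent stands free. The budget over this capture charge, 47.0 %, lies below the 49.9 % reached at 80.0 d, so the line reads 2.9 points low.

A neighbour flask with 0.0063 M of capture agent has, by the budget, a plateau of 18.6 %. Computed, it stands at 19.6 %, with 67 % of its reagent left.

The earlier runs and the new flask stem from a simulated flask with constants of no real substance; the scatter is artificial.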